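**Retrosynthetic overview**

- The C40 chain is cut at C11=C12 and C11'=C12' (two Wittig reactions) into a C10 dialdehyde and two C15 phosphonium salts. Ring A is the reduced (4S, all-equatorial) form of ring B, so both salts come from one ketone.
- Enabling feature of ring B: O=C4'–C5'–C6'–C7'=C8' is a γ,δ-unsaturated ketone, and C6' is tied back to C4' by the bridge C1'–C2'–C3'. Moving the C5'–C6' bond to an O–C8' bond gives an eight-membered 2-methylene-oxocene.
- Key step: transannular Claisen ring contraction (8 → 6). It forms C5'–C6', the C4' ketone, the 7'E alkene and the C6' stereocentre (chirality transfer from the C8' carbinol).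
- The oxocene comes from an eight-membered lactone (lactonisation, then methylenation). The carbinol comes from a catalytic asymmetric alkynylation of a C5 enal, the Z-alkene from semihydrogenation. The C5' methyl is added after the contraction, trans, by β-keto ester dianion methylation.
- Ring order: eight-membered lactone ring (step 7), then the cyclohexanone ring by contraction (step 9); ring A is this same ring after reduction (step 15).

Key step: step 9

Remark: carotenoid numbering is used for positions (ring B C1'–C6', side chain C7'–C11'; unprimed numbers for ring A).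
Remark: the C5' methyl is not carried through the ring contraction (a Z-ethylidene ether should emerge cis through the same chair array) and is not set by α-epimerisation (the gem-dimethyl group and the ring carbonyl are assumed to leave cis and trans close in energy); it is set kinetically in step 11 and the ketone is then kept away from equilibrating base or acid.
Remark: in step 4 the (R,R) ligand is assumed to give the (7S) alcohol; if the sense proves opposite, the (S,S) ligand is used.

**Route**

Step 1
Reactants: 1 isobutyraldehyde, 2 methyl acrylate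
Product: 4 methyl 4,4-dimethyl-5-oxopentanoate, via pyrrolidine enamine 3 (not isolated)
Conditions: pyrrolidine (1.1 equiv), PhMe, reflux (−H2O); 2, MeCN, 80 °C; aq AcOH, rt
Reagents that add atoms: water, O
Why: Stork enamine Michael addition, in which the enamine of the α,α-disubstituted aldehyde can add only once to the acrylate and hydrolysis returns the aldehyde next to the new quaternary carbon (C1 and C1' of the target); no stereocentre is formed.

Step 2
Reactants: 4 methyl 4,4-dimethyl-5-oxopentanoate
Product: 5 methyl 4,4-dimethylhex-5-ynoate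
Conditions: dimethyl (1-diazo-2-oxopropyl)phosphonate, K2CO3, MeOH, 0 °C → rt
Reagents that add atoms: dimethyl (1-diazo-2-oxopropyl)phosphonate, CC(=O)C(=[N+]=[N-])P(=O)(OC)OC
Why: Ohira–Bestmann (Seyferth–Gilbert) homologation of a non-enolisable α-quaternary aldehyde to the terminal alkyne under K2CO3/MeOH, conditions that leave the methyl ester unchanged; no stereocentre.

Step 3
Reactants: 6 (tert-butyldimethylsilyloxy)acetaldehyde, 7 2-(triphenylphosphoranylidene)propanal
Product: 8 (2E)-4-[(tert-butyldimethylsilyl)oxy]-2-methylbut-2-enal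
Conditions: CH2Cl2, rt → 40 °C
Reagents that add atoms: none
Why: Wittig olefination with a formyl-stabilised ylide, which is E-selective and should stop after one olefination because the conjugated, α-branched enal product is far less electrophilic than 6.

Step 4
Reactants: 5 methyl 4,4-dimethylhex-5-ynoate, 8 (2E)-4-[(tert-butyldimethylsilyl)oxy]-2-methylbut-2-enal
Product: 9 methyl (7S,8E)-10-[(tert-butyldimethylsilyl)oxy]-7-hydroxy-4,4,8-trimethyldec-8-en-5-ynoate
Conditions: Me2Zn (3 equiv), (R,R)-ProPhenol ligand (20 mol %), Ph3P=O (40 mol %), PhMe, 0 °C → rt; aq NH4Cl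
Reagents that add atoms: none
Why: catalytic enantioselective alkynylation of an aldehyde by an alkynylzinc formed in situ (dinuclear zinc amino-alkoxide catalysis), a reaction type suited to α-branched enals and tolerant of esters, in which the ligand enantiomer fixes the aldehyde face and is chosen to give the (7S) carbinol, the future C8/C8' centre.

Step 5
Reactants: 9 methyl (7S,8E)-10-[(tert-butyldimethylsilyl)oxy]-7-hydroxy-4,4,8-trimethyldec-8-en-5-ynoate
Product: 10 methyl (5Z,7R,8E)-10-[(tert-butyldimethylsilyl)oxy]-7-hydroxy-4,4,8-trimethyldeca-5,8-dienoate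
Conditions: H2 (1 atm), Pd/CaCO3–Pb(OAc)2 (Lindlar catalyst), quinoline, EtOAc, rt
Reagents that add atoms: none
Why: Lindlar semihydrogenation, whose syn addition of H2 to the disubstituted alkyne gives the Z-alkene while the trisubstituted alkene, the ester and the silyl ether are inert and the carbinol centre is untouched (its descriptor becomes R only through the priority rules).

Step 6
Reactants: 10 methyl (5Z,7R,8E)-10-[(tert-butyldimethylsilyl)oxy]-7-hydroxy-4,4,8-trimethyldeca-5,8-dienoate
Product: 11 (5Z,7R,8E)-10-[(tert-butyldimethylsilyl)oxy]-7-hydroxy-4,4,8-trimethyldeca-5,8-dienoic acid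
Conditions: LiOH·H2O, THF/MeOH/H2O, rt; then 1 M HCl to pH 4–5, 0 °C
Reagents that add atoms: lithium hydroxide, [Li+].[OH-]
Why: ester saponification, tolerated by the base-stable silyl ether and bis-allylic alcohol, with a cold and only mildly acidic work-up so that the carbinol is not ionised.

Step 7
Reactants: 11 (5Z,7R,8E)-10-[(tert-butyldimethylsilyl)oxy]-7-hydroxy-4,4,8-trimethyldeca-5,8-dienoic acid
Product: 13 (6Z,8R)-8-[(2E)-4-[(tert-butyldimethylsilyl)oxy]but-2-en-2-yl]-5,5-dimethyl-3,4,5,8-tetrahydro-2H-oxocin-2-one, via mixed anhydride 12 (not isolated)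
Conditions: 2-methyl-6-nitrobenzoic anhydride (1.3 equiv), DMAP (3 equiv), CH2Cl2 (2 mM), rt, slow addition of 11
Reagents that add atoms: none
Why: Shiina macrolactonisation (acyl activation, so the carbinol centre is retained), in which the Z-alkene and the gem-dimethyl group (Thorpe–Ingold effect) pre-organise the chain for eight-membered ring closure, high dilution suppresses oligomers and the base-only medium does not ionise the bis-allylic carbinol.

Step 8
Reactants: 13 (6Z,8R)-8-[(2E)-4-[(tert-butyldimethylsilyl)oxy]but-2-en-2-yl]-5,5-dimethyl-3,4,5,8-tetrahydro-2H-oxocin-2-one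
Product: 14 (2R,3Z)-2-[(2E)-4-[(tert-butyldimethylsilyl)oxy]but-2-en-2-yl]-5,5-dimethyl-8-methylidene-5,6,7,8-tetrahydro-2H-oxocine
Conditions: Cp2TiMe2 (2.5 equiv), PhMe, 65 °C, dark; filtration through basic Al2O3
Reagents that add atoms: dimethyltitanocene Cp2TiMe2, C[Ti](C)(C1C=CC=C1)C1C=CC=C1
Why: Petasis methylenation, which converts the lactone carbonyl into the exocyclic enol ether under non-acidic conditions compatible with the allylic C–O bond and the silyl ether, and any material that already rearranges at this temperature is ketone 15 and converges.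

Step 9
Reactants: 14 (2R,3Z)-2-[(2E)-4-[(tert-butyldimethylsilyl)oxy]but-2-en-2-yl]-5,5-dimethyl-8-methylidene-5,6,7,8-tetrahydro-2H-oxocine
Product: 15 (3R)-3-[(1E,3E)-5-[(tert-butyldimethylsilyl)oxy]-3-methylpenta-1,3-dien-1-yl]-4,4-dimethylcyclohexan-1-one
Conditions: PhMe (0.02 M), Et3N (1 mol %), 100–110 °C, base-washed glassware
Reagents that add atoms: none
Why: Proposed new method: the exocyclic enol ether (C5'H2=C4'–O) and the in-ring allylic ether (O–C8'–C7'=C6') of 14 make up an allyl vinyl ether, so heating should bring about a concerted, suprafacial [3,3] (Claisen) shift in which C5' bonds across the ring to C6' while O–C8' breaks, which contracts the eight-membered ring to the cyclohexanone and turns O, C8' and C7' into the carbonyl oxygen and the exocyclic E-alkene. The closest known reactions are the Claisen ring expansions of methylenated vinyl lactones (exocyclic enol ether, exocyclic allyl unit) and the ester-enolate Claisen ring contractions of unsaturated medium and large lactones (in-ring allyl unit); the exo-enol-ether/in-ring-allyl combination on an eight-membered ring is the untested part. The six-membered ring closes by transannular C–C bond formation through a chair-like six-atom array fused in bicyclo[3.3.1] fashion to the chair of the nascent ring, a boat array being excluded because the three-atom bridge C3'–C2'–C1' could then not span C4' and C6'. The C6' stereocentre is controlled by the C8' carbinol centre (1,3-chirality transfer): the butenyl group on C8' stays anti to C6' to avoid A(1,3) strain with the cis C1' quaternary carbon, which fixes the face of the allyl unit that carries O and therefore the face of C6' that is attacked, and gives the 7'E geometry. The selectivity needed is for the in-ring allyl unit over the exocyclic C9'=C10' alkene (a ring-expanding [3,3] path to a ten-membered enone) and against ionisation of the bis-allylic ether: the first should be secured by the strain-free transition state and product of the contraction against a trans-cyclodecene-like alternative, the second by acid-free conditions, with C=O formation and loss of medium-ring strain as driving force.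

Step 10
Reactants: 15 (3R)-3-[(1E,3E)-5-[(tert-butyldimethylsilyl)oxy]-3-methylpenta-1,3-dien-1-yl]-4,4-dimethylcyclohexan-1-one
Product: 16 prop-2-en-1-yl (4R)-4-[(1E,3E)-5-[(tert-butyldimethylsilyl)oxy]-3-methylpenta-1,3-dien-1-yl]-5,5-dimethyl-2-oxocyclohexane-1-carboxylate (C1 epimers)
Conditions: NaH (3 equiv), diallyl carbonate (3 equiv), THF, reflux; then AcOH
Reagents that add atoms: diallyl carbonate, C=CCOC(=O)OCC=C
Why: crossed Claisen condensation (C-acylation of the ketone enolate) under equilibrating conditions, which should acylate the less hindered α-carbon C3', remote from the C6' substituent, and is driven by the stabilised β-keto ester enolate; C6' is not enolisable and is untouched.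

Step 11
Reactants: 16 prop-2-en-1-yl (4R)-4-[(1E,3E)-5-[(tert-butyldimethylsilyl)oxy]-3-methylpenta-1,3-dien-1-yl]-5,5-dimethyl-2-oxocyclohexane-1-carboxylate
Product: 18 prop-2-en-1-yl (3S,4S)-4-[(1E,3E)-5-[(tert-butyldimethylsilyl)oxy]-3-methylpenta-1,3-dien-1-yl]-3,5,5-trimethyl-2-oxocyclohexane-1-carboxylate, via dilithium dianion 17 (not isolated)
Conditions: LiN(iPr)2 (2.2 equiv), THF, −78 → 0 °C; MeI (1.05 equiv), −78 → 0 °C; aq NH4Cl
Reagents that add atoms: iodomethane, CI
Why: γ-alkylation of a β-keto ester dianion, in which only the more basic, second-formed enolate terminus C5' (between C4' and C6') is alkylated and iodomethane should enter trans to the C6' side chain through the half-chair that has the chain pseudo-equatorial, the face syn to the axial C1' methyl being blocked, which sets C5' as S.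

Step 12
Reactants: 18 prop-2-en-1-yl (3S,4S)-4-[(1E,3E)-5-[(tert-butyldimethylsilyl)oxy]-3-methylpenta-1,3-dien-1-yl]-3,5,5-trimethyl-2-oxocyclohexane-1-carboxylate
Product: 19 (2S,3S)-3-[(1E,3E)-5-[(tert-butyldimethylsilyl)oxy]-3-methylpenta-1,3-dien-1-yl]-2,4,4-trimethylcyclohexan-1-one
Conditions: Pd(OAc)2 (5 mol %), PPh3 (20 mol %), HCO2H, Et3N, THF, rt → 40 °C
Reagents that add atoms: none
Why: palladium-catalysed deallylation–decarboxylation of an allyl β-keto ester (Tsuji–Trost-type ionisation), in which zerovalent palladium ionises the allyl ester, the β-keto carboxylate loses CO2 and formate reduces the allyl group, all under near-neutral conditions at C3', so the C5' centre α to the ketone is not equilibrated.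

Step 13
Reactants: 19 (2S,3S)-3-[(1E,3E)-5-[(tert-butyldimethylsilyl)oxy]-3-methylpenta-1,3-dien-1-yl]-2,4,4-trimethylcyclohexan-1-one
Product: 20 (2S,3S)-3-[(1E,3E)-5-hydroxy-3-methylpenta-1,3-dien-1-yl]-2,4,4-trimethylcyclohexan-1-one
Conditions: HF·pyridine, pyridine, THF, 0 °C → rt
Reagents that add atoms: none
Why: fluoride cleavage of the primary allylic silyl ether under pyridine-buffered conditions that should neither enolise the ketone nor isomerise the diene.

Step 14
Reactants: 20 (2S,3S)-3-[(1E,3E)-5-hydroxy-3-methylpenta-1,3-dien-1-yl]-2,4,4-trimethylcyclohexan-1-one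
Product: 21 [(2E,4E)-3-methyl-5-[(1S,2S)-2,6,6-trimethyl-3-oxocyclohexyl]penta-2,4-dien-1-yl]triphenylphosphonium bromide
Conditions: PPh3·HBr (1.05 equiv), MeOH, 0 °C → rt
Reagents that add atoms: triphenylphosphonium bromide (PPh3·HBr), [Br-].c1ccccc1[PH+](c1ccccc1)c1ccccc1
Why: allylic phosphonium salt formation (the standard preparation of C15 Wittig salts), in which acid-assisted loss of water gives the pentadienyl cation that PPh3 captures at the unhindered terminal carbon to give the thermodynamic 2E,4E salt, the ketone and both ring stereocentres being untouched.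

Step 15
Reactants: 20 (2S,3S)-3-[(1E,3E)-5-hydroxy-3-methylpenta-1,3-dien-1-yl]-2,4,4-trimethylcyclohexan-1-one
Product: 22 (1S,2S,3S)-3-[(1E,3E)-5-hydroxy-3-methylpenta-1,3-dien-1-yl]-2,4,4-trimethylcyclohexan-1-ol
Conditions: NaBH4, MeOH, −40 → −20 °C
Reagents that add atoms: none
Why: borohydride reduction of a conformationally biased cyclohexanone, in which hydride should attack axially on the chair that holds the methyl group and the side chain equatorial (only hydrogens are syn-axial to its path), giving the equatorial (1S) alcohol, cis to the side chain and trans to the methyl group.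

Step 16
Reactants: 22 (1S,2S,3S)-3-[(1E,3E)-5-hydroxy-3-methylpenta-1,3-dien-1-yl]-2,4,4-trimethylcyclohexan-1-ol
Product: 23 [(2E,4E)-5-[(1S,2S,3S)-3-hydroxy-2,6,6-trimethylcyclohexyl]-3-methylpenta-2,4-dien-1-yl]triphenylphosphonium bromide
Conditions: PPh3·HBr (1.05 equiv), MeOH, 0 °C → rt
Reagents that add atoms: triphenylphosphonium bromide (PPh3·HBr), [Br-].c1ccccc1[PH+](c1ccccc1)c1ccccc1
Why: allylic phosphonium salt formation as in step 14, in which only the primary allylic hydroxyl ionises and the secondary ring hydroxyl is unaffected.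

Step 17
Reactants: 23 [(2E,4E)-5-[(1S,2S,3S)-3-hydroxy-2,6,6-trimethylcyclohexyl]-3-methylpenta-2,4-dien-1-yl]triphenylphosphonium bromide, 24 (2E,4E,6E)-2,7-dimethylocta-2,4,6-trienedial
Product: 25 (2E,4E,6E,8E,10E,12E)-13-[(1S,2S,3S)-3-hydroxy-2,6,6-trimethylcyclohexyl]-2,7,11-trimethyltrideca-2,4,6,8,10,12-hexaenal
Conditions: 24 (3 equiv), NaOMe (1.05 equiv), CH2Cl2/MeOH, −10 °C → rt; then cat. I2, hexane, rt (Z→E)
Reagents that add atoms: none
Why: Wittig olefination of a semi-stabilised ylide with the symmetrical C10 dialdehyde used in excess, so that mono-condensation should dominate (the remaining formyl group of 25 is deactivated by the longer polyene), the new C11=C12 bond being equilibrated to E and the free hydroxyl tolerated.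

Step 18
Reactants: 25 (2E,4E,6E,8E,10E,12E)-13-[(1S,2S,3S)-3-hydroxy-2,6,6-trimethylcyclohexyl]-2,7,11-trimethyltrideca-2,4,6,8,10,12-hexaenal, 21 [(2E,4E)-3-methyl-5-[(1S,2S)-2,6,6-trimethyl-3-oxocyclohexyl]penta-2,4-dien-1-yl]triphenylphosphonium bromide
Product: 26 (all-E)-(4S,5S,6S,5'S,6'S)-4-hydroxy-5,6,5',6'-tetrahydro-β,β-caroten-4'-one (CNP0107241.1)
Conditions: 1,2-epoxybutane (excess), EtOH, 70 °C; then n-heptane, reflux (Z→E), crystallisation
Reagents that add atoms: none
Why: Wittig olefination in which base is generated only transiently by bromide opening of the epoxide, so the ketone α-centre C5' should not be equilibrated, the ylide reacts with the aldehyde far faster than with the hindered ring ketone, and heating equilibrates the new C11'=C12' bond to E.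

**Compound list**

1 | isobutyraldehyde | CC(C)C=O | starting material
2 | methyl acrylate | C=CC(=O)OC | starting material
3 | 1-(2-methylprop-1-en-1-yl)pyrrolidine | CC(C)=CN1CCCC1 | intermediate (not isolated)
4 | methyl 4,4-dimethyl-5-oxopentanoate | COC(=O)CCC(C)(C)C=O | intermediate
5 | methyl 4,4-dimethylhex-5-ynoate | COC(=O)CCC(C)(C)C#C | intermediate
6 | (tert-butyldimethylsilyloxy)acetaldehyde | CC(C)(C)[Si](C)(C)OCC=O | starting material
7 | 2-(triphenylphosphoranylidene)propanal | CC(C=O)=P(c1ccccc1)(c1ccccc1)c1ccccc1 | starting material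
8 | (2E)-4-[(tert-butyldimethylsilyl)oxy]-2-methylbut-2-enal | CC(C)(C)[Si](C)(C)OC/C=C(C)/C=O | intermediate
9 | methyl (7S,8E)-10-[(tert-butyldimethylsilyl)oxy]-7-hydroxy-4,4,8-trimethyldec-8-en-5-ynoate | COC(=O)CCC(C)(C)C#C[C@@H](O)/C(C)=C/CO[Si](C)(C)C(C)(C)C | intermediate
10 | methyl (5Z,7R,8E)-10-[(tert-butyldimethylsilyl)oxy]-7-hydroxy-4,4,8-trimethyldeca-5,8-dienoate | COC(=O)CCC(C)(C)/C=C\[C@@H](O)/C(C)=C/CO[Si](C)(C)C(C)(C)C | intermediate
11 | (5Z,7R,8E)-10-[(tert-butyldimethylsilyl)oxy]-7-hydroxy-4,4,8-trimethyldeca-5,8-dienoic acid | OC(=O)CCC(C)(C)/C=C\[C@@H](O)/C(C)=C/CO[Si](C)(C)C(C)(C)C | intermediate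
12 | mixed anhydride of 11 with 2-methyl-6-nitrobenzoic acid | Cc1cccc([N+](=O)[O-])c1C(=O)OC(=O)CCC(C)(C)/C=C\[C@@H](O)/C(C)=C/CO[Si](C)(C)C(C)(C)C | intermediate (not isolated)
13 | (6Z,8R)-8-[(2E)-4-[(tert-butyldimethylsilyl)oxy]but-2-en-2-yl]-5,5-dimethyl-3,4,5,8-tetrahydro-2H-oxocin-2-one | O=C1CCC(C)(C)/C=C\[C@@H](O1)/C(C)=C/CO[Si](C)(C)C(C)(C)C | intermediate
14 | (2R,3Z)-2-[(2E)-4-[(tert-butyldimethylsilyl)oxy]but-2-en-2-yl]-5,5-dimethyl-8-methylidene-5,6,7,8-tetrahydro-2H-oxocine | C=C1CCC(C)(C)/C=C\[C@@H](O1)/C(C)=C/CO[Si](C)(C)C(C)(C)C | intermediate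
15 | (3R)-3-[(1E,3E)-5-[(tert-butyldimethylsilyl)oxy]-3-methylpenta-1,3-dien-1-yl]-4,4-dimethylcyclohexan-1-one | CC(C)(C)[Si](C)(C)OC/C=C(C)/C=C/[C@H]1CC(=O)CCC1(C)C | intermediate
16 | prop-2-en-1-yl (4R)-4-[(1E,3E)-5-[(tert-butyldimethylsilyl)oxy]-3-methylpenta-1,3-dien-1-yl]-5,5-dimethyl-2-oxocyclohexane-1-carboxylate (C1 epimers) | CC(C)(C)[Si](C)(C)OC/C=C(C)/C=C/[C@H]1CC(=O)C(C(=O)OCC=C)CC1(C)C | intermediate
17 | dilithium dianion of 16 | [Li+].[Li+].CC(C)(C)[Si](C)(C)OC/C=C(C)/C=C/[C@H]1C=C([O-])C(=C([O-])OCC=C)CC1(C)C | intermediate (not isolated)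
18 | prop-2-en-1-yl (3S,4S)-4-[(1E,3E)-5-[(tert-butyldimethylsilyl)oxy]-3-methylpenta-1,3-dien-1-yl]-3,5,5-trimethyl-2-oxocyclohexane-1-carboxylate (C1 epimers) | CC(C)(C)[Si](C)(C)OC/C=C(C)/C=C/[C@H]1[C@H](C)C(=O)C(C(=O)OCC=C)CC1(C)C | intermediate
19 | (2S,3S)-3-[(1E,3E)-5-[(tert-butyldimethylsilyl)oxy]-3-methylpenta-1,3-dien-1-yl]-2,4,4-trimethylcyclohexan-1-one | CC(C)(C)[Si](C)(C)OC/C=C(C)/C=C/[C@H]1[C@H](C)C(=O)CCC1(C)C | intermediate
20 | (2S,3S)-3-[(1E,3E)-5-hydroxy-3-methylpenta-1,3-dien-1-yl]-2,4,4-trimethylcyclohexan-1-one | OC/C=C(C)/C=C/[C@H]1[C@H](C)C(=O)CCC1(C)C | intermediate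
21 | [(2E,4E)-3-methyl-5-[(1S,2S)-2,6,6-trimethyl-3-oxocyclohexyl]penta-2,4-dien-1-yl]triphenylphosphonium bromide | [Br-].c1ccccc1[P+](c1ccccc1)(c1ccccc1)C/C=C(C)/C=C/[C@H]1[C@H](C)C(=O)CCC1(C)C | intermediate
22 | (1S,2S,3S)-3-[(1E,3E)-5-hydroxy-3-methylpenta-1,3-dien-1-yl]-2,4,4-trimethylcyclohexan-1-ol | OC/C=C(C)/C=C/[C@H]1[C@H](C)[C@@H](O)CCC1(C)C | intermediate
23 | [(2E,4E)-5-[(1S,2S,3S)-3-hydroxy-2,6,6-trimethylcyclohexyl]-3-methylpenta-2,4-dien-1-yl]triphenylphosphonium bromide | [Br-].c1ccccc1[P+](c1ccccc1)(c1ccccc1)C/C=C(C)/C=C/[C@H]1[C@H](C)[C@@H](O)CCC1(C)C | intermediate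
24 | (2E,4E,6E)-2,7-dimethylocta-2,4,6-trienedial | O=C/C(C)=C/C=C/C=C(C)/C=O | starting material
25 | (2E,4E,6E,8E,10E,12E)-13-[(1S,2S,3S)-3-hydroxy-2,6,6-trimethylcyclohexyl]-2,7,11-trimethyltrideca-2,4,6,8,10,12-hexaenal | CC(/C=C/C=C(C)/C=C/[C@H]1[C@H](C)[C@@H](O)CCC1(C)C)=C\C=C\C=C(C)\C=O | intermediate
26 | (all-E)-(4S,5S,6S,5'S,6'S)-4-hydroxy-5,6,5',6'-tetrahydro-β,β-caroten-4'-one (CNP0107241.1) | CC(/C=C/C=C(C)/C=C/[C@H]1[C@H](C)[C@@H](O)CCC1(C)C)=C\C=C\C=C(C)\C=C\C=C(C)\C=C\[C@H]1[C@H](C)C(=O)CCC1(C)C | target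

**Totals and risks**

Total steps: 18. Longest linear sequence: 16 steps (steps 1, 2, 4–13, 15–18).

Steps most likely to fail:

1. Step 9 (proposed new method). What may go wrong: the [3,3] shift may run through the exocyclic C9'=C10' alkene instead (ring expansion to a ten-membered enone), or traces of acid may ionise the bis-allylic ether or move the exocyclic double bond into the ring before rearrangement. Fallback (known chemistry; acyclic [3,3] shift, then ring closure): the route is left at 10. Acetylation (Ac2O, pyridine, DMAP) should give the allylic acetate F1. Ireland–Claisen rearrangement (LiN(iPr)2, Me3SiCl, THF, −78 °C → rt; both esters are enolised, only the allyl ester rearranges, with the same C8' → C6' transfer) should then give the acid F2. Methylation (Me3SiCHN2) gives the diester F3. Dieckmann cyclisation (KOtBu, THF) gives the β-keto ester F4 together with its regioisomer F5. Both are dealkoxycarbonylated (Krapcho, LiCl, wet DMSO, 130 °C) to the same ketone 15, where the route is rejoined; this path also avoids the medium ring of steps 6–8.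

2. Step 11. What may go wrong: insufficient facial selectivity in the C-methylation (cis C5'/C6' epimer), or proton transfer between the dianion and the product. Fallback (the methyl centre is set in a sigmatropic step instead of an alkylation): the route is left at 10. Propionylation (EtCOCl, pyridine) should give the propionate F6. Ireland–Claisen rearrangement through the Z lithium enolate (LiN(iPr)2, THF/DMPU, Me3SiCl), whose chair array places the methyl group anti to C7', should give the acid F7. Methylation (Me3SiCHN2) gives the diester F8. Kinetic Dieckmann cyclisation (LiN(SiMe3)2, THF, −78 °C, enolisation of the less hindered ester only) gives the β-keto ester F9. Krapcho dealkoxycarbonylation (LiCl, wet DMSO, lowest effective temperature) returns to ketone 19.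

3. Step 18. What may go wrong: partial enolisation of the keto phosphonium salt under the olefination conditions (loss of the C5' configuration), sluggish reaction of its ylide, or incomplete Z→E equilibration of the long polyene. Fallback (reversed polarity): 20 is oxidised (MnO2, CH2Cl2) to the C15 keto aldehyde F10. 25 is reduced (NaBH4, MeOH, 0 °C) to the C25 diol F11 and converted (PPh3·HBr, MeOH) into the C25 phosphonium bromide F12. The ylide of F12, pre-formed with NaOMe (1 equiv) at −20 °C, is then treated with F10, so that the ketone never meets free base, and the route is rejoined at 26.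

**Further compounds**

F1 | step 9 | methyl (5Z,7R,8E)-7-acetoxy-10-[(tert-butyldimethylsilyl)oxy]-4,4,8-trimethyldeca-5,8-dienoate | COC(=O)CCC(C)(C)/C=C\[C@@H](OC(C)=O)/C(C)=C/CO[Si](C)(C)C(C)(C)C
F2 | step 9 | (3R,4E,6E)-8-[(tert-butyldimethylsilyl)oxy]-3-(5-methoxy-2-methyl-5-oxopentan-2-yl)-6-methylocta-4,6-dienoic acid | CC(C)(C)[Si](C)(C)OC/C=C(C)/C=C/[C@@H](CC(O)=O)C(C)(C)CCC(=O)OC
F3 | step 9 | methyl (5R,6E,8E)-10-[(tert-butyldimethylsilyl)oxy]-5-(2-methoxy-2-oxoethyl)-4,4,8-trimethyldeca-6,8-dienoate | CC(C)(C)[Si](C)(C)OC/C=C(C)/C=C/[C@@H](CC(=O)OC)C(C)(C)CCC(=O)OC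
F4 | step 9 | methyl (4R)-4-[(1E,3E)-5-[(tert-butyldimethylsilyl)oxy]-3-methylpenta-1,3-dien-1-yl]-5,5-dimethyl-2-oxocyclohexane-1-carboxylate | CC(C)(C)[Si](C)(C)OC/C=C(C)/C=C/[C@H]1CC(=O)C(C(=O)OC)CC1(C)C
F5 | step 9 | methyl (2S)-2-[(1E,3E)-5-[(tert-butyldimethylsilyl)oxy]-3-methylpenta-1,3-dien-1-yl]-3,3-dimethyl-6-oxocyclohexane-1-carboxylate | CC(C)(C)[Si](C)(C)OC/C=C(C)/C=C/[C@H]1C(C(=O)OC)C(=O)CCC1(C)C
F6 | step 11 | methyl (5Z,7R,8E)-10-[(tert-butyldimethylsilyl)oxy]-4,4,8-trimethyl-7-(propanoyloxy)deca-5,8-dienoate | COC(=O)CCC(C)(C)/C=C\[C@@H](OC(=O)CC)/C(C)=C/CO[Si](C)(C)C(C)(C)C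
F7 | step 11 | (2S,3S,4E,6E)-8-[(tert-butyldimethylsilyl)oxy]-3-(5-methoxy-2-methyl-5-oxopentan-2-yl)-2,6-dimethylocta-4,6-dienoic acid | CC(C)(C)[Si](C)(C)OC/C=C(C)/C=C/[C@@H]([C@H](C)C(O)=O)C(C)(C)CCC(=O)OC
F8 | step 11 | methyl (5S,6E,8E)-10-[(tert-butyldimethylsilyl)oxy]-5-[(2S)-1-methoxy-1-oxopropan-2-yl]-4,4,8-trimethyldeca-6,8-dienoate | CC(C)(C)[Si](C)(C)OC/C=C(C)/C=C/[C@@H]([C@H](C)C(=O)OC)C(C)(C)CCC(=O)OC
F9 | step 11 | methyl (3S,4S)-4-[(1E,3E)-5-[(tert-butyldimethylsilyl)oxy]-3-methylpenta-1,3-dien-1-yl]-3,5,5-trimethyl-2-oxocyclohexane-1-carboxylate | CC(C)(C)[Si](C)(C)OC/C=C(C)/C=C/[C@H]1[C@H](C)C(=O)C(C(=O)OC)CC1(C)C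
F10 | step 18 | (2E,4E)-3-methyl-5-[(1S,2S)-2,6,6-trimethyl-3-oxocyclohexyl]penta-2,4-dienal | O=C/C=C(C)/C=C/[C@H]1[C@H](C)C(=O)CCC1(C)C
F11 | step 18 | (2E,4E,6E,8E,10E,12E)-13-[(1S,2S,3S)-3-hydroxy-2,6,6-trimethylcyclohexyl]-2,7,11-trimethyltrideca-2,4,6,8,10,12-hexaen-1-ol | CC(/C=C/C=C(C)/C=C/[C@H]1[C@H](C)[C@@H](O)CCC1(C)C)=C\C=C\C=C(C)\CO
F12 | step 18 | [(2E,4E,6E,8E,10E,12E)-13-[(1S,2S,3S)-3-hydroxy-2,6,6-trimethylcyclohexyl]-2,7,11-trimethyltrideca-2,4,6,8,10,12-hexaen-1-yl]triphenylphosphonium bromide | CC(/C=C/C=C(C)/C=C/[C@H]1[C@H](C)[C@@H](O)CCC1(C)C)=C\C=C\C=C(C)\C[P+](c1ccccc1)(c1ccccc1)c1ccccc1.[Br-]
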